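**Retrosynthetic overview**

1. Enabling feature: C6 of the 1,2-dioxane (ring O1–O2–C3–C4–C5–C6, numbered with the acid chain C1–C14) is a peroxide-bearing quaternary carbon bonded directly to vinylic C7, and C8 of the C7=C8 alkene is fully substituted; C6 can therefore react as a ring peroxycarbenium ion (C6=O1+) and C7 as the ipso carbon of a 2,2-dialkylvinylsilane.
2. Disconnection 1 (last step): C6–C7, between a 6-methoxy-1,2-dioxane (cyclic peroxyketal carrying C3 and C4) and an (E)-alkenylsilane (C7–C14, carrying C10); the union makes the bond and sets quaternary C6 under control of the trans C3/C4 ring substituents.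
3. Disconnection 2: O2–C3 of the 1,2-dioxane, the only ring, closed before the key step by 6-exo peroxy-Michael addition of a C6 methoxy hydroperoxy ketal to the C2=C3 enoate, with C4 controlling C3.
4. Both ethyl-bearing stereocentres, C4 and C10, lie in the same CH(Et)(CH2)(CH=CH) unit, so both halves are cut from one ester, ethyl (R,E)-3-ethylhept-4-enoate (Et2Zn addition to (E)-pent-2-enal, then a chirality-transferring Johnson–Claisen rearrangement).
5. Ester to silane: reduction, alkyne homologation, methylalumination/iodination, silylation. Ester to peroxyketal: ethyl ketone, ozonolysis, Wittig olefination, hydroperoxyketalisation, ring closure.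

Key step: step 13

Remark: 16 and 17 are carried as mixtures of C6 epimers; this is assumed to be harmless because C6 becomes planar in step 13.

**Route**

Step 1
Reactants: 1 (E)-pent-2-enal
Product: 2 (R,E)-hept-4-en-3-ol
Conditions: Et2Zn (1.6 equiv), (+)-MIB [(2R)-3-exo-morpholinoisoborneol] (4 mol %), hexane/toluene, 0 °C; aq NH4Cl
Reagents that add atoms: diethylzinc, CC[Zn]CC
Why: Amino-alcohol-catalysed enantioselective 1,2-addition of a dialkylzinc to an aldehyde, in which the (+)-ligand, antipode of the one known to give (S)-carbinols, should direct ethyl transfer to the aldehyde face that gives the R allylic alcohol, the E double bond of the enal being carried over unchanged.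

Step 2
Reactants: 2 (R,E)-hept-4-en-3-ol
Product: 4 ethyl (R,E)-3-ethylhept-4-enoate, via mixed ketene acetal 3 (not isolated)
Conditions: MeC(OEt)3 (6 equiv), EtCO2H (5 mol %), 138 °C, EtOH distilled off
Reagents that add atoms: triethyl orthoacetate, CC(OCC)(OCC)OCC
Why: Johnson–Claisen rearrangement, in which the chair transition state of 3 with the carbinol ethyl group equatorial transfers the C–O stereocentre suprafacially across the E allyl unit to the new C–C stereocentre (R to R) and forms the new double bond E.

Step 3
Reactants: 4 ethyl (R,E)-3-ethylhept-4-enoate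
Product: 5 (R,E)-3-ethylhept-4-enal
Conditions: i-Bu2AlH (1.05 equiv), CH2Cl2, −78 °C; MeOH, aq potassium sodium tartrate
Reagents that add atoms: none
Why: Partial reduction of an ester with i-Bu2AlH, in which the tetrahedral aluminium hemiacetal persists at −78 °C until work-up so that the aldehyde is released without over-reduction and the β-stereocentre is not involved.

Step 4
Reactants: 5 (R,E)-3-ethylhept-4-enal
Product: 6 (R,E)-4-ethyloct-5-en-1-yne
Conditions: dimethyl (1-diazo-2-oxopropyl)phosphonate (1.3 equiv), K2CO3 (2 equiv), MeOH, 0 °C to rt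
Reagents that add atoms: dimethyl (1-diazo-2-oxopropyl)phosphonate, CC(=O)C(=[N+]=[N-])P(=O)(OC)OC
Why: Seyferth–Gilbert homologation in the Ohira–Bestmann variant, in which the diazomethylphosphonate anion formed in the flask converts the aldehyde into the terminal alkyne through a vinylidene carbene and 1,2-hydride shift under base too mild to move the isolated E alkene.

Step 5
Reactants: 6 (R,E)-4-ethyloct-5-en-1-yne
Product: 8 (1E,4R,5E)-4-ethyl-1-iodo-2-methylocta-1,5-diene, via alkenylalane 7 (not isolated)
Conditions: Me3Al (2.5 equiv), Cp2ZrCl2 (0.25 equiv), CH2Cl2, 0 °C to rt; I2 (1.3 equiv), THF, −30 to 0 °C; aq K2CO3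
Reagents that add atoms: trimethylaluminium, C[Al](C)C; iodine, II
Why: Negishi zirconium-catalysed carboalumination, in which CH3 and Al add syn to the terminal alkyne with Al at the terminal carbon and iodinolysis of the C–Al bond with retention gives the E iodide, while the internal disubstituted alkene is inert.

Step 6
Reactants: 8 (1E,4R,5E)-4-ethyl-1-iodo-2-methylocta-1,5-diene
Product: 10 [(1E,4R,5E)-4-ethyl-2-methylocta-1,5-dien-1-yl]trimethylsilane, via alkenyllithium 9 (not isolated)
Conditions: t-BuLi (2.1 equiv), Et2O, −78 °C; Me3SiCl (1.5 equiv), −78 °C to rt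
Reagents that add atoms: chlorotrimethylsilane, C[Si](C)(C)Cl
Why: Iodine–lithium exchange and electrophilic silylation of the alkenyllithium both occur with retention of the double-bond geometry.

Step 7
Reactants: 4 ethyl (R,E)-3-ethylhept-4-enoate
Product: 11 (R,E)-3-ethyl-N-methoxy-N-methylhept-4-enamide
Conditions: MeNH(OMe)·HCl (1.6 equiv), i-PrMgCl (3.2 equiv), THF, −20 to 0 °C
Reagents that add atoms: N,O-dimethylhydroxylamine hydrochloride, CNOC.Cl
Why: Aminolysis of the ester by the magnesium amide of N,O-dimethylhydroxylamine gives the Weinreb amide (acyl substitution) without touching the β-stereocentre.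

Step 8
Reactants: 11 (R,E)-3-ethyl-N-methoxy-N-methylhept-4-enamide
Product: 12 (R,E)-5-ethylnon-6-en-3-one
Conditions: EtMgBr (1.5 equiv), THF, 0 °C; aq NH4Cl
Reagents that add atoms: ethylmagnesium bromide, CC[Mg]Br
Why: Weinreb ketone synthesis, in which the chelated tetrahedral intermediate survives until work-up so that exactly one ethyl group is added.

Step 9
Reactants: 12 (R,E)-5-ethylnon-6-en-3-one
Product: 14 (R)-2-ethyl-4-oxohexanal, via ozonide 13 (not isolated)
Conditions: O3, CH2Cl2, −78 °C; Me2S (5 equiv), −78 °C to rt; concentrate (propanal removed), used crude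
Reagents that add atoms: ozone, [O-][O+]=O
Why: Ozonolysis with reductive work-up (Criegee mechanism through ozonide 13) cleaves the only C=C bond and leaves the ketone alone, and because the stereocentre is now α to the aldehyde, 14 is used at once without chromatography.

Step 10
Reactants: 14 (R)-2-ethyl-4-oxohexanal
Product: 15 methyl (R,E)-4-ethyl-6-oxooct-2-enoate
Conditions: Ph3P=CHCO2Me (1.3 equiv), CH2Cl2, 0 °C to rt
Reagents that add atoms: methyl (triphenylphosphoranylidene)acetate, COC(=O)C=P(c1ccccc1)(c1ccccc1)c1ccccc1
Why: Wittig olefination with a stabilised ylide reacts only at the aldehyde, gives the E enoate and is neutral enough to preserve the α-stereocentre, which becomes the allylic C4 centre.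

Step 11
Reactants: 15 methyl (R,E)-4-ethyl-6-oxooct-2-enoate
Product: 16 methyl (2E,4R)-4-ethyl-6-hydroperoxy-6-methoxyoct-2-enoate (both C6 epimers)
Conditions: urea·H2O2 (5 equiv), Sc(OTf)3 (5 mol %), MeOH, rt
Reagents that add atoms: hydrogen peroxide (from its urea adduct), OO; methanol, CO
Why: Sc(OTf)3-catalysed hydroperoxyketalisation of the ketone in methanol, a known reaction of δ-oxo-α,β-unsaturated esters, forms C6 as a mixture that is of no consequence because it is erased in step 13.

Step 12
Reactants: 16 methyl (2E,4R)-4-ethyl-6-hydroperoxy-6-methoxyoct-2-enoate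
Product: 17 methyl 2-[(3S,4R)-4,6-diethyl-6-methoxy-1,2-dioxan-3-yl]acetate (both C6 epimers)
Conditions: Et2NH (0.5 equiv), CF3CH2OH, rt
Reagents that add atoms: none
Why: Intramolecular peroxy-Michael (oxa-Michael) addition, 6-exo-trig, in which the allylic C4–H eclipses the double bond and the tethered hydroperoxide should add anti to the C4 ethyl group, so that C3 is set S and the CH2CO2Me and C4 ethyl groups become trans (both equatorial), the isomer that reversibility of the addition also favours.

Step 13
Reactants: 17 methyl 2-[(3S,4R)-4,6-diethyl-6-methoxy-1,2-dioxan-3-yl]acetate; 10 [(1E,4R,5E)-4-ethyl-2-methylocta-1,5-dien-1-yl]trimethylsilane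
Product: 19 methyl 2-[(3S,4R,6S)-4,6-diethyl-6-[(1E,4R,5E)-4-ethyl-2-methylocta-1,5-dien-1-yl]-1,2-dioxan-3-yl]acetate, via peroxycarbenium triflate 18 (not isolated)
Conditions: 10 (1.5 equiv), TMSOTf (0.3 equiv), 2,6-di-tert-butyl-4-methylpyridine (0.5 equiv), 4 Å MS, CH2Cl2, −78 to −40 °C; Et3N
Reagents that add atoms: none
Why: Proposed new method: TMSOTf silylates the exocyclic methoxy oxygen of 17, MeOSiMe3 leaves, and the ring peroxycarbenium ion 18 (C6=O1+) is attacked at C6 by the silicon-bearing carbon of 10 to give a tertiary carbocation at the methyl-bearing carbon β to silicon, from which Me3Si+ is lost to triflate, restoring the C7=C8 bond with retention of the E geometry and regenerating TMSOTf. The closest known reaction type is the Lewis-acid-mediated Hosomi–Sakurai allylation and Mukaiyama-type silyl enol ether addition of peroxyketal-derived peroxycarbenium ions, together with the ipso substitution of vinylsilanes by oxocarbenium ions; a 2,2-dialkylvinylsilane is defended as nucleophile because its attack creates a tertiary cation, which should make it about as nucleophilic as allyltrimethylsilane. No ring is closed in this step: the 1,2-dioxane is carried in from 17, and both C6 epimers of 17 converge on the same cation. The new quaternary stereocentre C6 is controlled by the ring: in the half-chair of 18 the trans C3 and C4 substituents are both pseudo-equatorial, and attack along the axial trajectory that leads directly to a chair places the alkenyl group axial, cis to the C3 CH2CO2Me group and trans to the C4 ethyl group, which is 6S. The step needs ionisation of the exocyclic C6–OMe bond and not of the ring C6–OO bond (secured by the more basic methoxy oxygen and by the reversibility of ring opening), attack by the vinylsilane and not by the 1,2-disubstituted alkene of 10 (secured by the tertiary β-silyl cation), and survival of the allylic tertiary C6–O bond of the product (secured by −78 °C, substoichiometric TMSOTf and a hindered pyridine that traps TfOH).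

**Compound list**

1 | (E)-pent-2-enal | CC/C=C/C=O | starting material
2 | (R,E)-hept-4-en-3-ol | CC[C@@H](O)/C=C/CC | intermediate
3 | (R,E)-3-[(1-ethoxyethenyl)oxy]hept-4-ene (mixed ketene acetal) | CC[C@@H](OC(=C)OCC)/C=C/CC | intermediate (not isolated)
4 | ethyl (R,E)-3-ethylhept-4-enoate | CCOC(=O)C[C@@H](CC)/C=C/CC | intermediate
5 | (R,E)-3-ethylhept-4-enal | O=CC[C@@H](CC)/C=C/CC | intermediate
6 | (R,E)-4-ethyloct-5-en-1-yne | C#CC[C@@H](CC)/C=C/CC | intermediate
7 | [(1E,4R,5E)-4-ethyl-2-methylocta-1,5-dien-1-yl]dimethylalumane | CC/C=C/[C@H](CC)C/C(C)=C/[Al](C)C | intermediate (not isolated)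
8 | (1E,4R,5E)-4-ethyl-1-iodo-2-methylocta-1,5-diene | CC/C=C/[C@H](CC)C/C(C)=C/I | intermediate
9 | [(1E,4R,5E)-4-ethyl-2-methylocta-1,5-dien-1-yl]lithium | CC/C=C/[C@H](CC)C/C(C)=C/[Li] | intermediate (not isolated)
10 | [(1E,4R,5E)-4-ethyl-2-methylocta-1,5-dien-1-yl]trimethylsilane | CC/C=C/[C@H](CC)C/C(C)=C/[Si](C)(C)C | intermediate
11 | (R,E)-3-ethyl-N-methoxy-N-methylhept-4-enamide | CON(C)C(=O)C[C@@H](CC)/C=C/CC | intermediate
12 | (R,E)-5-ethylnon-6-en-3-one | CCC(=O)C[C@@H](CC)/C=C/CC | intermediate
13 | (5R)-5-(5-ethyl-1,2,4-trioxolan-3-yl)heptan-3-one (ozonide, ring stereoisomers) | CCC(=O)C[C@@H](CC)C1OC(CC)OO1 | intermediate (not isolated)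
14 | (R)-2-ethyl-4-oxohexanal | CCC(=O)C[C@@H](CC)C=O | intermediate
15 | methyl (R,E)-4-ethyl-6-oxooct-2-enoate | CCC(=O)C[C@@H](CC)/C=C/C(=O)OC | intermediate
16 | methyl (2E,4R)-4-ethyl-6-hydroperoxy-6-methoxyoct-2-enoate (both C6 epimers) | CCC(OC)(OO)C[C@@H](CC)/C=C/C(=O)OC | intermediate
17 | methyl 2-[(3S,4R)-4,6-diethyl-6-methoxy-1,2-dioxan-3-yl]acetate (both C6 epimers) | CCC1(OC)C[C@@H](CC)[C@H](CC(=O)OC)OO1 | intermediate
18 | (5R,6S)-3,5-diethyl-6-(2-methoxy-2-oxoethyl)-5,6-dihydro-4H-1,2-dioxin-2-ium trifluoromethanesulfonate | CCC1=[O+]O[C@@H](CC(=O)OC)[C@H](CC)C1.[O-]S(=O)(=O)C(F)(F)F | intermediate (not isolated)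
19 | methyl 2-[(3S,4R,6S)-4,6-diethyl-6-[(1E,4R,5E)-4-ethyl-2-methylocta-1,5-dien-1-yl]-1,2-dioxan-3-yl]acetate | CC/C=C/[C@H](CC)C/C(C)=C/[C@]1(CC)C[C@@H](CC)[C@H](CC(=O)OC)OO1 | target

**Step count and risks**

Total step count: 13. Longest linear sequence: 9 steps (1, 2, 7, 8, 9, 10, 11, 12, 13).

Step 13 (Proposed new method). The C–C bond formation may be outrun by acid-induced ring-opening ionisation and fragmentation of the peroxide or by protodesilylation of the silane. Facial selectivity at C6 may erode through attack on a twist conformer, and the product may ionise at its allylic C6–O bond. The fallback uses known chemistry, sets out from iodide 8 and keto enoate 15, and makes the C6–C7 bond at the ketone oxidation level. Iodine–lithium exchange of 8 (t-BuLi, Et2O, −78 °C, giving 9) and transmetalation with anhydrous CeCl3 would give the alkenylcerium reagent dichloro[(1E,4R,5E)-4-ethyl-2-methylocta-1,5-dien-1-yl]cerium F1. Its 1,2-addition to the ketone of 15 (THF, −78 °C; organocerium reagents spare enoates and do not enolise ketones) should give the tertiary allylic alcohol methyl (2E,4R,7E,10R,11E)-4,6,10-triethyl-6-hydroxy-8-methyltetradeca-2,7,11-trienoate F2 as both C6 epimers. Acid-catalysed perhydrolysis (H2O2 in Et2O, cat. H2SO4, 0 °C; SN1 substitution through the allylic cation) would give the tertiary hydroperoxide methyl (2E,4R,7E,10R,11E)-4,6,10-triethyl-6-hydroperoxy-8-methyltetradeca-2,7,11-trienoate F3. Et2NH in CF3CH2OH would then close the 1,2-dioxane by the peroxy-Michael reaction of step 12 and give 19 together with its C6 epimer methyl 2-[(3S,4R,6R)-4,6-diethyl-6-[(1E,4R,5E)-4-ethyl-2-methylocta-1,5-dien-1-yl]-1,2-dioxan-3-yl]acetate F4, to be separated by chromatography. The fallback rejoins the route at 19. Its price is loss of control at C6 and allylic transposition during perhydrolysis; the transposed C8 hydroperoxide cannot close a six-membered ring and would be removed.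

Step 12. Facial selectivity at C3 may be incomplete in the ring closure, and forcing the equilibration with stronger base risks base-induced fragmentation of the peroxide. The fallback changes the acceptor geometry so that allylic 1,3-strain, not a weak conformational preference, fixes the C4–H in the plane of the double bond. Setting out from aldehyde 14, Still–Gennari olefination ((CF3CH2O)2P(O)CH2CO2Me, KN(SiMe3)2, 18-crown-6, THF, −78 °C) would give methyl (R,Z)-4-ethyl-6-oxooct-2-enoate F5. Hydroperoxyketalisation as in step 11 would give methyl (2Z,4R)-4-ethyl-6-hydroperoxy-6-methoxyoct-2-enoate F6, and Et2NH in CF3CH2OH would close the ring, rejoining the route at 17.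

Step 9. The α-stereocentre of the γ-keto aldehyde may epimerise, or the aldehyde may undergo intramolecular aldol condensation, during concentration and olefination. The fallback bypasses the aldehyde. Setting out from ketone 12, cross-metathesis with methyl acrylate (second-generation Hoveyda–Grubbs catalyst, CH2Cl2, 40 °C) would exchange the propylidene terminus for CHCO2Me with E selectivity and rejoin the route at 15. This fallback makes no new compound (F0).

**Further compounds**

F1 | step 13 | dichloro[(1E,4R,5E)-4-ethyl-2-methylocta-1,5-dien-1-yl]cerium | CC/C=C/[C@H](CC)C/C(C)=C/[Ce](Cl)Cl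
F2 | step 13 | methyl (2E,4R,7E,10R,11E)-4,6,10-triethyl-6-hydroxy-8-methyltetradeca-2,7,11-trienoate (both C6 epimers) | CC/C=C/[C@H](CC)C/C(C)=C/C(O)(CC)C[C@@H](CC)/C=C/C(=O)OC
F3 | step 13 | methyl (2E,4R,7E,10R,11E)-4,6,10-triethyl-6-hydroperoxy-8-methyltetradeca-2,7,11-trienoate (both C6 epimers) | CC/C=C/[C@H](CC)C/C(C)=C/C(OO)(CC)C[C@@H](CC)/C=C/C(=O)OC
F4 | step 13 | methyl 2-[(3S,4R,6R)-4,6-diethyl-6-[(1E,4R,5E)-4-ethyl-2-methylocta-1,5-dien-1-yl]-1,2-dioxan-3-yl]acetate | CC/C=C/[C@H](CC)C/C(C)=C/[C@@]1(CC)C[C@@H](CC)[C@H](CC(=O)OC)OO1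
F5 | step 12 | methyl (R,Z)-4-ethyl-6-oxooct-2-enoate | CCC(=O)C[C@@H](CC)/C=C\C(=O)OC
F6 | step 12 | methyl (2Z,4R)-4-ethyl-6-hydroperoxy-6-methoxyoct-2-enoate (both C6 epimers) | CCC(OC)(OO)C[C@@H](CC)/C=C\C(=O)OC
F0 | step 9 | none | none
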